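The dawn flask, which is the asked flask followed so far, kept 58.7% of its starting complex at 10.0 min and 60.3% at 120 min, a leftover that had stopped falling by the first reading and needs explaining before any option is judged.

| setting | dawn | autumn | flask |
|---|---|---|---|
| starting complex | 0.010 M | 0.020 M | 0.010 M |
| incoming ligand | 5 mM | 5 mM | 5.00 mM |
| leaving ligand | 5 mM | 5 mM | 5.00 mM |
| scavenger | 0.015 M | 0.015 M | 0.0150 M |
| temperature | 90 °C | 75 °C | 90 °C |
| remark | the very flask that is asked about, followed so far | run made earlier |  |
| time |  |  | 2.0 h |

| run | time / min | complex with one exchanged / % | starting complex / % |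
|---|---|---|---|
| dawn | 10.0 | 31.0 | 58.7 |
| dawn | 20.0 | 31.6 | 59.9 |
| dawn | 50.0 | 30.5 | 59.7 |
| dawn | 120 | 32.1 | 60.3 |
| autumn | 1.33 | 14.5 | 82.6 |
| autumn | 3.00 | 18.9 | 77.7 |
| autumn | 4.00 | 19.1 | 77.9 |
| autumn | 5.00 | 18.5 | 78.1 |

(standard deviation of a reading: 0.5 percentage points)

- red: at 2.0 h raise the temperature by 20 K, then wait 2.0 h
- grey: at 2.0 h add incoming ligand, 100% of the amount charged, then wait 2.0 h
- violet: change nothing and wait 2.0 h more
- teal: at 2.0 h add starting complex, 50.0% of the amount charged, then wait 2.0 h

- additions bring no volume worth counting
- a reading or a percentage of leaving ligand counts all its forms, free or not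

1. complex with one exchanged, in percent of the starting complex first charged, at 2.0 h
2. which option adds most complex with one exchanged ("none" when 2 percentage points or less is all one gets) (red / grey / violet / teal / none)
3. complex with one exchanged present, in percent of the starting complex first charged, after red
4. complex with one exchanged present, in percent of the starting complex first charged, after teal

Incoming ligand is the limiting reagent of the asked flask, charged at 5.00 mM against 0.010 M of starting complex, so its balance is the reckoning to write. The exchange budget, 50.0%, is the incoming ligand charged as a share of the starting complex charged; each exchange costs one incoming ligand, so the exchanges made, counted in percent of the charge, cannot pass it.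

With the main step by itself, starting complex and incoming ligand giving complex with one exchanged and leaving ligand, the budget buys 50.0% of that complex and leaves 50.0% of starting complex. The dawn readings, however, average 59.6% of starting complex and 31.3% of complex with one exchanged, so 9.05% of the charge is missing.

Adding a second exchange, which reads that gap as complex with two exchanged at 2 ligands each, brings the bill to 49.4%, against the budget of 50.0%. The autumn run, colder at 75 °C and charged with 0.020 M of starting complex, has a budget of 25.0%, and its last reading bills 25.3%.

Then comes the rest: the leaving ligand charged and released comes to 10.0 mM, less than the 0.0150 M of scavenger, so the scavenger charged covers that amount, with 5.00 mM to spare.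

The reckoning here therefore commits to 31.3% for now and the same after red and teal, since neither brings incoming ligand. Grey raises the budget to 100%, more than the 50.0% that red, violet and teal keep, so the reckoning here names grey as best.

The forecast gave 31.4% (30.7% to 32.1%), 0.1 percentage points above that mean, with 31.4% after red, 31.4% after teal and grey as best, holding that “the plateaus mean the incoming ligand has run out, not that equilibrium was reached”.

    starting complex + incoming ligand ⇌ leaving ligand + complex with one exchanged (K = 19.0, k = 4.30 L mol⁻¹ s⁻¹, Ea = 65.0 kJ mol⁻¹, ΔH = 19.0 kJ mol⁻¹)
    complex with one exchanged + incoming ligand ⇌ leaving ligand + complex with two exchanged (K = 1.90, k = 4.40 L mol⁻¹ s⁻¹, Ea = 51.0 kJ mol⁻¹, ΔH = −9.00 kJ mol⁻¹)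
    complex with two exchanged + incoming ligand ⇌ leaving ligand + complex with three exchanged (K = 2.00, k = 0.670 L mol⁻¹ s⁻¹, Ea = 47.0 kJ mol⁻¹, ΔH = −5.00 kJ mol⁻¹)
    leaving ligand + incoming ligand ⇌ idle adduct, settled at all times (K = 3500 L mol⁻¹, ΔH = −4.00 kJ mol⁻¹)
    scavenger + leaving ligand → scavenged by-product (k = 58.0 L mol⁻¹ s⁻¹, Ea = 35.0 kJ mol⁻¹)
    (constants at 90 °C)

The flask gives 30.7%, the same 30.7% after red and 30.7% after teal, while grey adds 11 points. At 120 min the free incoming ligand stands at 0%, and the complexes bill 50.0% against the budget of 50.0%. A neighbour charged with 0.0040 M of starting complex has a budget of 125%, and it ends with 33.5% of complex with one exchanged, 39.7% with two and 4.01% with three, a bill of 125%.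

(The data are calculated with made-up constants, and the scatter is random.)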